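## Retrosynthetic overview

1. The target is epigallocatechin-(4β→6)-epigallocatechin 3-O-gallate; it is released last by hydrogenolysis of a tetradeca-O-benzyl-8,8'-dibromo precursor (17).
2. Key disconnection: ring C of the gallated (lower) unit is cut at C4–C3 and O1–C2, giving an ortho-quinone methide of lower ring A (exocyclic CH2=C4a–C8a=O) and the (Z)-enol gallate 15, which already carries ring B, the cis C2/C3 relation and the galloyl ester.
3. Enabling feature: C4 of the lower unit is an unsubstituted benzylic CH2 ortho to the ring-A oxygen O1 (a latent 1-oxadiene), and the donor aryl on C2 polarises the 2π partner. Because the upper unit is first C-bonded to symmetric phloroglucinol, 4→6 versus 4→8 is decided by which phenol oxygen is left free (the one para to the interflavan bond), not by C6/C8 competition.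
4. Ring order: rings A, C and B of the upper unit come from (−)-epigallocatechin; lower ring A comes from phloroglucinol (C-arylation, O-differentiation, ortho-formylation, bromine capping); lower ring C is closed last, in the key step.
5. The enol gallate 15 comes from 3,4,5-tris(benzyloxy)benzaldehyde (via the alkyne) and 3,4,5-tris(benzyloxy)benzoic acid by ruthenium-catalysed anti-Markovnikov addition.

Key step: step 12

Assumption: 3,4,5-tris(benzyloxy)benzaldehyde is taken as a catalogue compound, and the chiral acid of step 12 is defined as the enantiomer that gives the (2R,3R) lower unit; the sense of induction has to be established by experiment.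

## Route

Step 1
Reactants: 1 (−)-epigallocatechin
Product: 2 5,7,3',4',5'-penta-O-benzyl-(−)-epigallocatechin
Conditions: BnBr (5.5 equiv), K2CO3, DMF, argon, 0 °C → rt
Reagents that add atoms: benzyl bromide, BrCc1ccccc1
Why: Williamson etherification with a carbonate base should alkylate the five phenols and leave the secondary 3-hydroxyl free, and the (2R,3R) centres are not touched because ring opening through a quinone methide is no longer possible once O-4' is alkylated.

Step 2
Reactants: 2 penta-O-benzyl-epigallocatechin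
Product: 3 4β-(2-ethoxyethoxy)-5,7,3',4',5'-penta-O-benzyl-epigallocatechin
Conditions: DDQ (2 equiv), 2-ethoxyethanol (5 equiv), CH2Cl2, rt
Reagents that add atoms: 2-ethoxyethanol, CCOCCO
Why: DDQ benzylic oxidation (hydride abstraction) at C4, which is activated by the ortho and para oxygens of ring A, gives a flavan-4-yl cation that the alcohol should trap on the face opposite to the 3-hydroxyl and 2-aryl groups.

Step 3
Reactants: 3 4β-(2-ethoxyethoxy) ether; 4 phloroglucinol
Product: 5 4β-(2,4,6-trihydroxyphenyl)-5,7,3',4',5'-penta-O-benzyl-epigallocatechin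
Conditions: 4 (5 equiv), TMSOTf (0.3 equiv), THF–CH2Cl2, −78 → −30 °C; aq. NaHCO3
Reagents that add atoms: none
Why: Lewis-acid ionisation of the C4 ether followed by Friedel–Crafts capture of the flavan-4-yl cation by phloroglucinol, whose three positions are equivalent so that no regiochemical question arises, should set the 4β (3,4-trans) centre by attack anti to the C3 and C2 substituents.

Step 4
Reactants: 5 phloroglucinol adduct
Product: 6 4β-[2,6-dihydroxy-4-(triisopropylsilyloxy)phenyl]-5,7,3',4',5'-penta-O-benzyl-epigallocatechin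
Conditions: TIPSCl (1.05 equiv), imidazole, DMF, −20 → 0 °C
Reagents that add atoms: triisopropylsilyl chloride, CC(C)[Si](Cl)(C(C)C)C(C)C
Why: Sterically governed silylation should pick the only phenol without an ortho substituent (the one para to the interflavan bond) over the two phenols that flank the flavanyl group and over the hindered secondary alcohol.

Step 5
Reactants: 6 mono-silyl ether
Product: 7 3,5,7,3',4',5'-hexa-O-benzyl-4β-[2,6-bis(benzyloxy)-4-(triisopropylsilyloxy)phenyl]-epigallocatechin
Conditions: NaH (4 equiv), BnBr (4 equiv), Bu4NI (cat.), DMF, 0 °C → rt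
Reagents that add atoms: benzyl bromide, BrCc1ccccc1
Why: Williamson etherification under irreversible deprotonation should benzylate the two hindered phenols and the 3-hydroxyl in one operation, so that every oxygen except the silyl-masked one becomes a hydrogenolysable ether.

Step 6
Reactants: 7 silyl ether
Product: 8 3,5,7,3',4',5'-hexa-O-benzyl-4β-[2,6-bis(benzyloxy)-4-hydroxyphenyl]-epigallocatechin
Conditions: Bu4NF (1.1 equiv), AcOH (1.1 equiv), THF, 0 °C
Reagents that add atoms: none
Why: Fluoride-induced cleavage of the aryl silyl ether should free the single phenol para to the interflavan bond, the oxygen that becomes O1 of the lower unit.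

Step 7
Reactants: 8 para-phenol
Product: 9 3,5,7,3',4',5'-hexa-O-benzyl-4β-[2,6-bis(benzyloxy)-3-formyl-4-hydroxyphenyl]-epigallocatechin
Conditions: MgCl2 (anhydrous, 2 equiv), Et3N (4 equiv), paraformaldehyde (6 equiv), THF, reflux
Reagents that add atoms: formaldehyde (as paraformaldehyde), C=O
Why: Magnesium-phenoxide-directed ortho-formylation (Casnati–Skattebøl) should place the CHO only ortho to the free phenol, and the two ortho positions are interchanged by rotation about the interflavan bond, so one constitution results.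

Step 8
Reactants: 9 salicylaldehyde
Product: 10 8-bromo-3,5,7,3',4',5'-hexa-O-benzyl-4β-[2,6-bis(benzyloxy)-3-bromo-5-formyl-4-hydroxyphenyl]-epigallocatechin
Conditions: NBS (2.1 equiv), CH2Cl2, −40 °C → rt
Reagents that add atoms: N-bromosuccinimide, O=C1CCC(=O)N1Br
Why: Electrophilic aromatic bromination should take the two most electron-rich open positions, C8 of upper ring A (the usual site in benzylated flavan-3-ols) and the last free carbon ortho to the phenol of the lower ring, which caps both rings against later Friedel–Crafts capture of the quinone methide.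

Step 9
Reactants: 10 dibromo aldehyde
Product: 11 8-bromo-3,5,7,3',4',5'-hexa-O-benzyl-4β-[2,6-bis(benzyloxy)-3-bromo-4-hydroxy-5-(hydroxymethyl)phenyl]-epigallocatechin
Conditions: NaBH4, THF–EtOH, 0 °C; pH 7 buffer work-up, used without chromatography on acidic silica
Reagents that add atoms: none
Why: Chemoselective hydride reduction of the aldehyde should give the 2-hydroxybenzyl alcohol that serves as the quinone-methide precursor.

Step 10
Reactants: 12 3,4,5-tris(benzyloxy)benzaldehyde
Product: 13 1,2,3-tris(benzyloxy)-5-ethynylbenzene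
Conditions: dimethyl (1-diazo-2-oxopropyl)phosphonate (1.3 equiv), K2CO3, MeOH–THF, rt
Reagents that add atoms: dimethyl (1-diazo-2-oxopropyl)phosphonate, COP(=O)(OC)C(=[N+]=[N-])C(C)=O
Why: Seyferth–Gilbert homologation in its Ohira–Bestmann form should convert the aldehyde into the terminal alkyne under mild base that leaves benzyl ethers alone.

Step 11
Reactants: 13 aryl alkyne; 14 3,4,5-tris(benzyloxy)benzoic acid
Product: 15 (Z)-2-[3,4,5-tris(benzyloxy)phenyl]ethenyl 3,4,5-tris(benzyloxy)benzoate
Conditions: Ru(C4H7)2(dppb) [bis(2-methylallyl)(1,4-bis(diphenylphosphino)butane)ruthenium] (2 mol %), toluene, 65 °C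
Reagents that add atoms: none
Why: Ruthenium-catalysed anti-Markovnikov hydro-oxycarbonylation of a terminal alkyne runs through a ruthenium vinylidene that the carboxylate attacks at the carbon bound to the metal, which should give the (Z)-enol ester.

Step 12
Reactants: 11 2-hydroxybenzyl alcohol; 15 (Z)-enol gallate (3 equiv)
Product: 17 tetradeca-O-benzyl-8,8'-dibromo derivative of the target, via ortho-quinone methide 16 (not isolated)
Conditions: the appropriate enantiomer of 3,3'-bis(2,4,6-triisopropylphenyl)-1,1'-binaphthyl-2,2'-diyl hydrogen phosphate (10 mol %), 5 Å molecular sieves, toluene, 0 °C → rt, slow addition of 11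
Reagents that add atoms: none
Why: Proposed new method: the chiral phosphoric acid should dehydrate 11 to the hydrogen-bonded ortho-quinone methide 16 (a 1-oxadiene made of the exocyclic CH2, C4a and C8a of lower ring A and the carbonyl oxygen), which undergoes an inverse-electron-demand oxa-[4+2] cycloaddition with the electron-rich Z-alkene of 15, forming C4–C3 at the methide carbon and O1–C2 at the quinone-methide oxygen with rearomatisation of ring A as driving force. The closest known reaction type is the chiral phosphoric acid catalysed [4+2] cycloaddition of in situ generated ortho-quinone methides with styrenes, enol ethers and enamides; new here are a methide carbon without substituent, a 1,2-disubstituted Z-enol ester as 2π partner and induction on the two alkene carbons only. Ring C of the lower unit is closed as a six-membered ring by an intermolecular, suprafacial, asynchronous [4+2] addition in which C–C bond formation leads and C–O closure follows inside the ion pair. C2 and C3 are created together: their cis relation is carried over from the Z geometry of 15, and their absolute (2R,3R) sense is to be set by the chiral phosphate bound to the quinone-methide oxygen, which has to differentiate the two faces of the alkene, while the three stereocentres of the upper unit are remote and should not interfere. Regiochemistry (aryl on C2, galloyloxy on C3) should follow because the 3,4,5-tris(benzyloxy)phenyl group stabilises positive charge at the carbon that bonds to oxygen better than the weakly donating acyloxy group does; the 4→6 connectivity is secured because the only free phenol of 11 is para to the interflavan bond, and the two bromine atoms block C8 of both units against Friedel–Crafts capture of 16.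

Step 13
Reactants: 17 protected dibromo dimer
Product: 18 epigallocatechin-(4β→6)-epigallocatechin 3-O-gallate (target)
Conditions: H2 (1 atm), Pd(OH)2/C, Et3N (2.2 equiv), THF–MeOH–H2O, rt; reversed-phase purification
Reagents that add atoms: none
Why: Heterogeneous palladium-catalysed hydrogenolysis should remove the fourteen benzyl ethers and both aryl bromides in one operation, while the gallate ester, the benzylic ring ethers and the interflavan bond are expected to persist under these mild, amine-buffered conditions.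

## Compound list

1 | (−)-epigallocatechin, (2R,3R)-2-(3,4,5-trihydroxyphenyl)chromane-3,5,7-triol | C1c2c(O)cc(O)cc2O[C@H](c2cc(O)c(O)c(O)c2)[C@@H]1O | starting material
2 | 5,7,3',4',5'-penta-O-benzyl-(−)-epigallocatechin (2R,3R; free 3-OH) | C1c2c(OCc3ccccc3)cc(OCc3ccccc3)cc2O[C@H](c2cc(OCc3ccccc3)c(OCc3ccccc3)c(OCc3ccccc3)c2)[C@@H]1O | intermediate
3 | 4β-(2-ethoxyethoxy)-5,7,3',4',5'-penta-O-benzyl-epigallocatechin (2R,3R; C4 ether trans to 3-OH) | CCOCCO[C@H]1c2c(OCc3ccccc3)cc(OCc3ccccc3)cc2O[C@H](c2cc(OCc3ccccc3)c(OCc3ccccc3)c(OCc3ccccc3)c2)[C@@H]1O | intermediate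
4 | phloroglucinol (benzene-1,3,5-triol) | Oc1cc(O)cc(O)c1 | starting material
5 | 4β-(2,4,6-trihydroxyphenyl)-5,7,3',4',5'-penta-O-benzyl-epigallocatechin (2R,3R; aryl trans to 3-OH) | Oc1cc(O)c([C@H]2c3c(OCc4ccccc4)cc(OCc4ccccc4)cc3O[C@H](c3cc(OCc4ccccc4)c(OCc4ccccc4)c(OCc4ccccc4)c3)[C@@H]2O)c(O)c1 | intermediate
6 | 4β-[2,6-dihydroxy-4-(triisopropylsilyloxy)phenyl]-5,7,3',4',5'-penta-O-benzyl-epigallocatechin | CC(C)[Si](Oc1cc(O)c([C@H]2c3c(OCc4ccccc4)cc(OCc4ccccc4)cc3O[C@H](c3cc(OCc4ccccc4)c(OCc4ccccc4)c(OCc4ccccc4)c3)[C@@H]2O)c(O)c1)(C(C)C)C(C)C | intermediate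
7 | 3,5,7,3',4',5'-hexa-O-benzyl-4β-[2,6-bis(benzyloxy)-4-(triisopropylsilyloxy)phenyl]-epigallocatechin | CC(C)[Si](Oc1cc(OCc2ccccc2)c([C@H]2c3c(OCc4ccccc4)cc(OCc4ccccc4)cc3O[C@H](c3cc(OCc4ccccc4)c(OCc4ccccc4)c(OCc4ccccc4)c3)[C@@H]2OCc2ccccc2)c(OCc2ccccc2)c1)(C(C)C)C(C)C | intermediate
8 | 3,5,7,3',4',5'-hexa-O-benzyl-4β-[2,6-bis(benzyloxy)-4-hydroxyphenyl]-epigallocatechin | Oc1cc(OCc2ccccc2)c([C@H]2c3c(OCc4ccccc4)cc(OCc4ccccc4)cc3O[C@H](c3cc(OCc4ccccc4)c(OCc4ccccc4)c(OCc4ccccc4)c3)[C@@H]2OCc2ccccc2)c(OCc2ccccc2)c1 | intermediate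
9 | 3,5,7,3',4',5'-hexa-O-benzyl-4β-[2,6-bis(benzyloxy)-3-formyl-4-hydroxyphenyl]-epigallocatechin | O=Cc1c(O)cc(OCc2ccccc2)c([C@H]2c3c(OCc4ccccc4)cc(OCc4ccccc4)cc3O[C@H](c3cc(OCc4ccccc4)c(OCc4ccccc4)c(OCc4ccccc4)c3)[C@@H]2OCc2ccccc2)c1OCc1ccccc1 | intermediate
10 | 8-bromo-3,5,7,3',4',5'-hexa-O-benzyl-4β-[2,6-bis(benzyloxy)-3-bromo-5-formyl-4-hydroxyphenyl]-epigallocatechin | O=Cc1c(O)c(Br)c(OCc2ccccc2)c([C@H]2c3c(OCc4ccccc4)cc(OCc4ccccc4)c(Br)c3O[C@H](c3cc(OCc4ccccc4)c(OCc4ccccc4)c(OCc4ccccc4)c3)[C@@H]2OCc2ccccc2)c1OCc1ccccc1 | intermediate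
11 | 8-bromo-3,5,7,3',4',5'-hexa-O-benzyl-4β-[2,6-bis(benzyloxy)-3-bromo-4-hydroxy-5-(hydroxymethyl)phenyl]-epigallocatechin | OCc1c(O)c(Br)c(OCc2ccccc2)c([C@H]2c3c(OCc4ccccc4)cc(OCc4ccccc4)c(Br)c3O[C@H](c3cc(OCc4ccccc4)c(OCc4ccccc4)c(OCc4ccccc4)c3)[C@@H]2OCc2ccccc2)c1OCc1ccccc1 | intermediate
12 | 3,4,5-tris(benzyloxy)benzaldehyde | O=Cc1cc(OCc2ccccc2)c(OCc2ccccc2)c(OCc2ccccc2)c1 | starting material
13 | 1,2,3-tris(benzyloxy)-5-ethynylbenzene | C#Cc1cc(OCc2ccccc2)c(OCc2ccccc2)c(OCc2ccccc2)c1 | intermediate
14 | 3,4,5-tris(benzyloxy)benzoic acid | OC(=O)c1cc(OCc2ccccc2)c(OCc2ccccc2)c(OCc2ccccc2)c1 | starting material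
15 | (Z)-2-[3,4,5-tris(benzyloxy)phenyl]ethenyl 3,4,5-tris(benzyloxy)benzoate | O=C(O/C=C\c1cc(OCc2ccccc2)c(OCc2ccccc2)c(OCc2ccccc2)c1)c1cc(OCc2ccccc2)c(OCc2ccccc2)c(OCc2ccccc2)c1 | intermediate
16 | ortho-quinone methide: 3,5-bis(benzyloxy)-2-bromo-6-methylidene-4-(8-bromo-hexa-O-benzyl-epigallocatechin-4β-yl)cyclohexa-2,4-dien-1-one | C=C1C(=O)C(Br)=C(OCc2ccccc2)C([C@H]2c3c(OCc4ccccc4)cc(OCc4ccccc4)c(Br)c3O[C@H](c3cc(OCc4ccccc4)c(OCc4ccccc4)c(OCc4ccccc4)c3)[C@@H]2OCc2ccccc2)=C1OCc1ccccc1 | intermediate
17 | 8-bromo-3,5,7,3',4',5'-hexa-O-benzyl-epigallocatechin-(4β→6)-8-bromo-5,7,3',4',5'-penta-O-benzyl-epigallocatechin 3-O-[3,4,5-tris(benzyloxy)benzoate] (both units 2R,3R; interflavan bond trans to upper O-3) | O=C(O[C@@H]1Cc2c(c(Br)c(OCc5ccccc5)c([C@H]3c4c(OCc5ccccc5)cc(OCc5ccccc5)c(Br)c4O[C@H](c4cc(OCc5ccccc5)c(OCc5ccccc5)c(OCc5ccccc5)c4)[C@@H]3OCc3ccccc3)c2OCc2ccccc2)O[C@@H]1c1cc(OCc2ccccc2)c(OCc2ccccc2)c(OCc2ccccc2)c1)c1cc(OCc2ccccc2)c(OCc2ccccc2)c(OCc2ccccc2)c1 | intermediate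
18 | epigallocatechin-(4β→6)-epigallocatechin 3-O-gallate: (2R,3R)-5,7-dihydroxy-2-(3,4,5-trihydroxyphenyl)-6-[(2R,3R)-3,5,7-trihydroxy-2-(3,4,5-trihydroxyphenyl)chroman-4β-yl]chroman-3-yl 3,4,5-trihydroxybenzoate (interflavan bond trans to the upper 3-OH) | O=C(O[C@@H]1Cc2c(cc(O)c([C@H]3c4c(O)cc(O)cc4O[C@H](c4cc(O)c(O)c(O)c4)[C@@H]3O)c2O)O[C@@H]1c1cc(O)c(O)c(O)c1)c1cc(O)c(O)c(O)c1 | target

## Step count and risks

Total step count: 13. Longest linear sequence: 11 (steps 1–9, 12, 13).

Steps most likely to fail:

1. Step 12 (proposed new method). The catalyst may discriminate the two alkene faces poorly, because the methide carbon carries no substituent and the dienophile has no hydrogen-bond donor. The cis relation may also leak if the addition becomes stepwise and the benzylic cation at C2 rotates before ring closure, and the acid may isomerise or hydrolyse the enol ester. The fallback gives up catalyst control and uses the known thermal hetero-Diels–Alder reaction of ortho-quinone methides with styrenes. It sets out from 11, which is heated with excess 15 in o-xylene at about 150 °C in a sealed tube without any acid, so that the quinone methide forms by thermal loss of water and adds suprafacially. Both cis adducts are then expected in comparable amounts: 17 and its diastereomer with the (2S,3S)-configured lower unit F1. Because the upper unit is enantiopure, these are diastereomers and would be separated by preparative HPLC. The fallback comes back to the route at 17.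

2. Step 4. Site selection between the three phenols may be incomplete, giving ortho-silylated or bis-silylated material that later ends up as the 4→8 series. The fallback moves the differentiation from the oxygens to the C-arylation step. It sets out from 3, which is benzylated at O-3 (NaH, BnBr, DMF) to the 3-O-benzyl-4β-(2-ethoxyethoxy) ether F2. F2 is coupled under TMSOTf in CH2Cl2 at −78 °C with commercial 3,5-bis(benzyloxy)phenol (Oc1cc(OCc2ccccc2)cc(OCc2ccccc2)c1, 4 equiv). The isomer arylated para to the free hydroxyl is 8 itself; the isomer arylated ortho to the hydroxyl, the 4β-[2-hydroxy-4,6-bis(benzyloxy)phenyl] compound F3, is likely to be a substantial or even the main product and would be removed by chromatography. The fallback comes back to the route at 8 and bypasses 5, 6 and 7.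

3. Step 3. The unprotected triol may be silylated on oxygen or dissolve poorly, O-alkylation or double arylation of phloroglucinol may compete, and the triflic acid set free may re-ionise the new aryl–C4 bond. The fallback changes leaving group and activation mode to a thiophilic, non-protic one. It sets out from 3, which undergoes thiolysis with 2-mercaptobenzothiazole (BF3·OEt2, CH2Cl2, 0 °C) to the 4β-(benzothiazol-2-ylthio) derivative F4. F4 is then activated with AgBF4 in THF at −78 °C in the presence of phloroglucinol (5 equiv), and capture of the cation anti to the C3 substituent should again give 5. The fallback comes back to the route at 5.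

Further compounds
F1 | step 12 | diastereomer of 17 with (2S,3S)-configured lower unit | O=C(O[C@H]1Cc2c(c(Br)c(OCc5ccccc5)c([C@H]3c4c(OCc5ccccc5)cc(OCc5ccccc5)c(Br)c4O[C@H](c4cc(OCc5ccccc5)c(OCc5ccccc5)c(OCc5ccccc5)c4)[C@@H]3OCc3ccccc3)c2OCc2ccccc2)O[C@H]1c1cc(OCc2ccccc2)c(OCc2ccccc2)c(OCc2ccccc2)c1)c1cc(OCc2ccccc2)c(OCc2ccccc2)c(OCc2ccccc2)c1
F2 | step 4 | 4β-(2-ethoxyethoxy)-3,5,7,3',4',5'-hexa-O-benzyl-epigallocatechin | CCOCCO[C@H]1c2c(OCc3ccccc3)cc(OCc3ccccc3)cc2O[C@H](c2cc(OCc3ccccc3)c(OCc3ccccc3)c(OCc3ccccc3)c2)[C@@H]1OCc1ccccc1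
F3 | step 4 | 3,5,7,3',4',5'-hexa-O-benzyl-4β-[2-hydroxy-4,6-bis(benzyloxy)phenyl]-epigallocatechin | Oc1cc(OCc2ccccc2)cc(OCc2ccccc2)c1[C@H]1c2c(OCc3ccccc3)cc(OCc3ccccc3)cc2O[C@H](c2cc(OCc3ccccc3)c(OCc3ccccc3)c(OCc3ccccc3)c2)[C@@H]1OCc1ccccc1
F4 | step 3 | 4β-(benzothiazol-2-ylthio)-5,7,3',4',5'-penta-O-benzyl-epigallocatechin | S(c1nc2ccccc2s1)[C@H]1c2c(OCc3ccccc3)cc(OCc3ccccc3)cc2O[C@H](c2cc(OCc3ccccc3)c(OCc3ccccc3)c(OCc3ccccc3)c2)[C@@H]1O
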